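## Structural features

The target 22 is a flavanone: aromatic ring A is fused through C4a and C8a to a dihydropyranone ring C (O1, C2, C3, C4=O), and a 3,4-dimethoxyphenyl ring B sits on C2. C2 is the only stereocentre (S); it is benzylic, carries O1 and lies β to the C4 ketone, so it has no neighbouring stereocentre to relay from and must be set on its own. This carbon is fragile in two ways: base can open ring C by retro-oxa-Michael expulsion of the C8a phenoxide (chalcone formation, loss of configuration), and acid or activation of the oxygen ionises the electron-rich benzylic C2–O1 bond. Ring A carries oxygen at C5, C7 and C8 next to O1 at C8a and has one hydrogen (C6). This 5,7,8 pattern is harder to place by electrophilic substitution of phloroglucinol-type phenols than the 5,6,7 isomer, and boronates on so electron-rich a ring are prone to protodeboronation. The real difficulty is to close ring C onto a correctly oxygenated ring A without breaking the C2–O1 bond and without exposing the finished ketone to base. The plan exploits the fact that C8a and C4a are adjacent carbons of ring A, bear O1 and the C4 acyl carbon, and are flanked by the oxygenated carbons C8 and C5. An aryne across C8a–C4a can therefore take up the alkoxide oxygen and the amide carbonyl of an intact (S)-3-aryl-3-hydroxypropanoyl chain, with boron at C8 standing in for the last oxygen.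

## Logic of the disconnections

22 is cut at the O–CH3 bond on C8, giving 21. The C8 substituent has a directing role earlier, so its oxygen can only be finished late. The forward step must methylate a hindered phenol without base strong enough to open ring C and without a hazardous diazo reagent.

21 is cut at the C8–O bond, which is replaced by the C8–B bond of 20. Boron is an oxygen surrogate that is electropositive and Lewis acidic, so it can bias an aryne where a methoxy group could not. The forward oxidation must outrun protodeboronation and leave the ketone and C2 alone.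

20 is cut at O1–C8a and C4–C4a, giving 11 and 14. These two bonds join ring A to a three-carbon chain that already holds the C2 stereocentre and the C4 oxidation level, so ring C and the full skeleton arise in one convergent operation and C2–O1 is never made by substitution at carbon. The forward step demands aryne generation that tolerates an alkoxide and a Weinreb amide, oxygen attack at C8a only, acylation of the C4a carbanion faster than its protonation, and a ketone that stays masked until the quench. The structures of 11 and 14 are kept; the improvement is that 14 enters as its pre-formed chloromagnesium alkoxide 15, in modest excess, and that the exchange reagent is added last.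

14 is cut at the amide C–N bond to 13, and 13 at the carbinol C–H bond to 12. The stereocentre is thus set by catalytic reduction of an aryl ketone, far from ring A, and the demand is high enantioselectivity plus an aminolysis that does not eliminate the β-hydroxyl.

11 is cut at the O–S bond to 10, and 10 at the aryl O–C(=O) bond to 8. The demand on the forward cleavage is that it spare the C–I bond and the labile C–B bond, which rules out hot hydroxide and aluminium hydrides.

8 is cut at the C–B bond to 4 and 5, 4 at the C–I bond to 2, and 2 at the carbamoyl O–C bond to 1. One directing group sends both substituents to its two ortho positions, each also flanked by a methoxy group, so the substitution pattern of ring A is fixed without ambiguity. The second metalation must tolerate the C–I bond, hence a lithium amide with in situ trapping.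

## Other disconnections considered

Alternative 1: The cut is the C4a–C5 bond of ring A, with C8–C8a cut one stage earlier, so ring A is grown onto a chiral dihydropyran.
- Forward step: the enol ether carbon (future C8a) of tert-butyl{[(2S,4S)-2-(3,4-dimethoxyphenyl)-3,4-dihydro-2H-pyran-4-yl]oxy}dimethylsilane A3 would be metalated and added to the ketone carbonyl of 3-methoxycyclobut-3-ene-1,2-dione A4, giving the 4-hydroxycyclobutenone A2. Heating A2 would open the four-membered ring to a dienylketene; 6π electrocyclisation onto the dihydropyran C=C and tautomerisation would give the hydroquinone A1 (a Moore-type rearrangement).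
- In its favour: the 5,7,8 pattern and the single C6 hydrogen follow from connectivity alone, O1–C2 is never touched, and the thermal rearrangement is an established reaction class. On regiochemical certainty and on precedent for the key step this alternative is better than the chosen plan.
- Against it here: A1 is at the wrong oxidation level at three positions (air-sensitive free phenols at C5 and C8, a silyl ether at C4), so double O-methylation, desilylation and alcohol oxidation must follow. A second stereocentre (C4) is carried and then destroyed. The allylic silyloxy group next to an enol ether invites Ferrier-type ionisation, the metalation needs a pyrophoric alkyllithium, and neither A3 nor A4 is an off-the-shelf material.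
- Comparison: on structure both plans keep the benzylic C–O bond intact (equal). On mechanism a pericyclic cascade with no regiochemical choice stands against a polar aryne addition that needs two directing groups (alternative better). On step economy about three steps to A3, two to A1 and three after it, plus the preparation of A4, make it equal at best and probably longer than the ten steps chosen here.

Alternative 2: The cut is the C3–C4 bond, formed as C3=C4 with C4 masked as a silyl enol ether.
- Forward step: the precursor A6 is the tert-butyldimethylsilyl enol ether derived from 1-(2-hydroxy-3,4,6-trimethoxyphenyl)ethan-1-one A7, whose phenolic oxygen carries an (S)-1-aryl-allyl group. A ruthenium alkylidene catalyst would load on the monosubstituted vinyl group and close onto the 1,1-disubstituted enol ether with loss of the C2 alkene, giving the 4-silyloxy-2H-chromene A5. Hydrolysis of the enol silane would then give 22 in one step.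
- In its favour: the ketone oxidation level is reached one step after the key step (better than the two steps needed here), all three ring A methoxy groups are present from the start, and the key step is catalytic (better in reagent economy than a stoichiometric aryne).
- Against it here: the stereocentre of A6 is allylic as well as benzylic on an electron-rich aryl group, so making the ether and enolising with a silyl triflate risk ionisation and SN1 or SN2′ scrambling. Ruthenium hydrides can isomerise the allyl ether. A5 is a 2-aryl-2H-chromene that can ring-open reversibly to an ortho-quinone methide dienone (loss of C2 configuration) and is acid-labile towards a flavylium ion. A7 carries the same 5,7,8 regiochemical problem and needs its own synthesis.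
- Comparison: on structure both leave C2–O1 intact once formed, but here it has to be formed at a more labile carbinol (chosen plan better). On step economy the alternative is shorter from A7 (better), and roughly equal once A7 and the chiral allyl unit are counted.

Alternative 3: The cuts are C3–C4 and O1–C2, made together in a [4+2] cycloaddition. That is two bonds and one ring, equal to the chosen key step.
- Forward step: 2-hydroxy-3,4,6-trimethoxybenzaldehyde A9 would be converted with an orthoformate and acid into its acetal, which ionises to the 4-methoxy ortho-quinone methide (a phenolic oxocarbenium ion). Inverse-demand hetero-Diels–Alder addition of 3,4-dimethoxystyrene A10 would give the 4-methoxyflavan A8.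
- In its favour: it is the shortest route by far (better than the chosen plan on step economy), both partners are simple, and the polarity of the partners fixes the orientation.
- Against it here: C2 would have to be set by an external chiral acid acting on a very reactive cation, in the presence of a styrene that oligomerises under acid. C4 arrives as a benzylic methyl ether, and its oxidation to the ketone must discriminate against the equally activated C2–H; over-oxidation to a flavylium ion or flavone and acid ionisation at C2 are the likely losses. A9 again carries the 5,7,8 problem.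
- Comparison: on mechanism both are two-bond annulations (equal), but here the stereocentre is created in the key step under catalyst control, while in the chosen plan it is a spectator set by a dependable ketone reduction (chosen plan better). On structure the chosen plan delivers the ketone level directly and the alternative does not.

Key step: step 8

Remark on the chemistry: the mapping from 11 to 20 is C1(OTf) → C8a, C2(I) → C4a, C3 → C5, C5 → C7, C6(B) → C8. The CIP order O > aryl > CH2 > H is unchanged throughout, so 14, 20 and 22 are all S and these structures are mutually consistent as drawn.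

## Route

Step 1
Reactants: 1 3,5-dimethoxyphenol
Product: 2 3,5-dimethoxyphenyl N,N-diethylcarbamate
Conditions: Et2NCOCl, K2CO3, MeCN, reflux
Reagents that add atoms: N,N-diethylcarbamoyl chloride, CCN(CC)C(Cl)=O
Why: O-Carbamoylation of the phenoxide; the diethylcarbamate is a strong director for ortho-lithiation, survives alkyllithium and lithium amide bases at −78 °C, and its oxygen later becomes the triflate leaving group.

Step 2
Reactants: 2 3,5-dimethoxyphenyl N,N-diethylcarbamate
Product: 4 2-iodo-3,5-dimethoxyphenyl N,N-diethylcarbamate, via aryllithium 3 (not isolated)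
Conditions: s-BuLi, TMEDA, THF, −78 °C; then I2, −78 °C to rt
Reagents that add atoms: iodine, II
Why: Directed ortho-metalation: carbamate and neighbouring methoxy group cooperate, so lithiation should occur between them and not between the two methoxy groups; at −78 °C the aryllithium 3 is trapped by iodine before an anionic Fries shift can set in.

Step 3
Reactants: 4 2-iodo-3,5-dimethoxyphenyl N,N-diethylcarbamate; 5 2-isopropoxy-4,4,5,5-tetramethyl-1,3,2-dioxaborolane
Product: 8 2-iodo-3,5-dimethoxy-6-(4,4,5,5-tetramethyl-1,3,2-dioxaborolan-2-yl)phenyl N,N-diethylcarbamate, via aryllithium 6 (not isolated), via lithium borate 7 (not isolated)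
Conditions: lithium 2,2,6,6-tetramethylpiperidide (LiTMP, from 2,2,6,6-tetramethylpiperidine and n-BuLi), 5 present from the start, THF, −78 °C; then AcOH, −78 °C to rt
Reagents that add atoms: none
Why: Directed ortho-metalation with in situ trapping: a lithium amide deprotonates the remaining carbamate-flanked position without the iodine–lithium exchange an alkyllithium would cause, and the boron electrophile already present captures 6 before iodine can migrate between aryl anions; acetic acid releases the neutral boronate from 7.

Step 4
Reactants: 8 2-iodo-3,5-dimethoxy-6-(4,4,5,5-tetramethyl-1,3,2-dioxaborolan-2-yl)phenyl N,N-diethylcarbamate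
Product: 10 2-iodo-3,5-dimethoxy-6-(4,4,5,5-tetramethyl-1,3,2-dioxaborolan-2-yl)phenol, via zirconium aryloxide 9 (not isolated)
Conditions: Cp2Zr(H)Cl (3 equiv), THF, rt; then H2O
Reagents that add atoms: none
Why: Reductive cleavage of the aryl O-carbamate: hydrozirconation of the carbamate C=O and collapse of the adduct leave the aryloxide on zirconium and release diethylformamide under neutral, non-aqueous conditions, which should spare the C–I bond and the protodeboronation-prone C–B bond that hot hydroxide or LiAlH4 would not.

Step 5
Reactants: 10 2-iodo-3,5-dimethoxy-6-(4,4,5,5-tetramethyl-1,3,2-dioxaborolan-2-yl)phenol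
Product: 11 2-iodo-3,5-dimethoxy-6-(4,4,5,5-tetramethyl-1,3,2-dioxaborolan-2-yl)phenyl trifluoromethanesulfonate
Conditions: Tf2O, pyridine, CH2Cl2, 0 °C
Reagents that add atoms: trifluoromethanesulfonic anhydride, O=S(=O)(OS(=O)(=O)C(F)(F)F)C(F)(F)F
Why: O-Sulfonylation of the phenol; triflic anhydride is reactive enough for a phenol flanked on both sides, and the product has iodide ortho to triflate as needed for exchange–elimination.

Step 6
Reactants: 12 ethyl 3-(3,4-dimethoxyphenyl)-3-oxopropanoate
Product: 13 ethyl (3S)-3-(3,4-dimethoxyphenyl)-3-hydroxypropanoate
Conditions: RuCl(p-cymene)[(S,S)-TsDPEN] (1 mol %), HCO2H/Et3N (5:2), 40 °C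
Reagents that add atoms: none
Why: Noyori asymmetric transfer hydrogenation of an aryl ketone: the (S,S) ligand delivers hydride to the face that gives the S carbinol when aryl outranks the second substituent (here CH2CO2Et), as with simple aryl methyl ketones; formic acid avoids pressurised hydrogen.

Step 7
Reactants: 13 ethyl (3S)-3-(3,4-dimethoxyphenyl)-3-hydroxypropanoate
Product: 14 (3S)-3-(3,4-dimethoxyphenyl)-3-hydroxy-N-methoxy-N-methylpropanamide
Conditions: MeNH(OMe)·HCl, i-PrMgCl, THF, −20 to 0 °C; then AcOH
Reagents that add atoms: N,O-dimethylhydroxylamine hydrochloride, CNOC.Cl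
Why: Aminolysis of the ester by the chloromagnesium amide of N,O-dimethylhydroxylamine (Weinreb amidation); the hydroxyl is carried as its magnesium alkoxide, and at or below 0 °C neither β-elimination nor retro-aldol cleavage should compete, so the stereocentre is untouched.

Step 8
Reactants: 11 2-iodo-3,5-dimethoxy-6-(4,4,5,5-tetramethyl-1,3,2-dioxaborolan-2-yl)phenyl trifluoromethanesulfonate; 14 (3S)-3-(3,4-dimethoxyphenyl)-3-hydroxy-N-methoxy-N-methylpropanamide
Product: 20 (2S)-2-(3,4-dimethoxyphenyl)-5,7-dimethoxy-8-(4,4,5,5-tetramethyl-1,3,2-dioxaborolan-2-yl)chroman-4-one, via magnesium alkoxide 15 (not isolated), via aryl Grignard 16 (not isolated), via aryne 17 (not isolated), via ether Grignard 18 (not isolated), via tetrahedral chelate 19 (not isolated)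
Conditions: 14 (1.5 equiv), i-PrMgCl·LiCl (1.5 equiv), THF, −40 °C; add 11 (1.0 equiv), −78 °C; i-PrMgCl·LiCl (1.1 equiv, slow addition), −78 °C to rt; then AcOH, −20 °C
Reagents that add atoms: none
Why: Proposed new method: iodine–magnesium exchange at the iodinated carbon of 11, fast at −78 °C because of the ortho triflate, gives 16, which loses chloromagnesium triflate to form aryne 17 across the future C8a–C4a bond. The pre-formed chloromagnesium alkoxide 15 adds through oxygen at C8a, and the C4a arylmagnesium 18 so formed attacks the Weinreb carbonyl to give the chelated adduct 19, which releases the ketone only on the acetic acid quench, so the flavanone never meets base. The closest known reaction types are the annulation of arynes with salicylates to xanthones (heteroatom addition, then intramolecular acyl substitution by the aryl anion) and the boron-proximal addition of heteroatom nucleophiles to 3-borylarynes made by the same exchange–elimination. Ring C closes by 6-exo-trig attack of the aryl carbanion on the amide carbonyl through a six-membered magnesium chelate; the first C–O bond is intermolecular and closes no ring. No stereocentre is created: C2 comes from 14 and keeps its S configuration because its C–O bond is never broken and the weakly basic magnesium species do not deprotonate C3. The selectivity needed is regiochemical: the C5 methoxy group beside C4a stabilises negative charge there inductively, and the electropositive boryl group beside C8a, which can also pre-coordinate the alkoxide, makes C8a the electrophilic terminus, so both flanking groups send oxygen to C8a. Chemoselectivity rests on the order of addition: the alkoxide is made first and the exchange reagent is added last and slowly, so it is consumed by the exchange and not by the amide or the aryne.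

Step 9
Reactants: 20 (2S)-2-(3,4-dimethoxyphenyl)-5,7-dimethoxy-8-(4,4,5,5-tetramethyl-1,3,2-dioxaborolan-2-yl)chroman-4-one
Product: 21 (2S)-2-(3,4-dimethoxyphenyl)-8-hydroxy-5,7-dimethoxychroman-4-one
Conditions: NaBO3·4H2O, THF/aq NaH2PO4–Na2HPO4 buffer (pH 7), 0 °C to rt
Reagents that add atoms: sodium perborate (used as the tetrahydrate), [Na+].[O-]OB=O
Why: ipso-Oxidation of the aryl boronate (peroxide adds to boron, aryl shifts from boron to oxygen, the borate ester hydrolyses); near-neutral perborate should act faster than protodeboronation and is too weakly basic to open ring C by retro-oxa-Michael elimination, so C2 keeps its configuration.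

Step 10
Reactants: 21 (2S)-2-(3,4-dimethoxyphenyl)-8-hydroxy-5,7-dimethoxychroman-4-one
Product: 22 (2S)-2-(3,4-dimethoxyphenyl)-5,7,8-trimethoxychroman-4-one
Conditions: MeOH, PPh3, DIAD, THF, 0 °C to rt
Reagents that add atoms: methanol, CO
Why: Mitsunobu O-alkylation of the phenol by methanol: the phenoxide attacks the methoxyphosphonium ion under essentially neutral conditions, so ring C is not opened and C2 is not epimerised; it replaces toxic diazo reagents and strongly basic methylations.

## Compound list

1 | 3,5-dimethoxyphenol | COc1cc(O)cc(OC)c1 | starting material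
2 | 3,5-dimethoxyphenyl N,N-diethylcarbamate | COc1cc(OC)cc(OC(=O)N(CC)CC)c1 | intermediate
3 | [2-(diethylcarbamoyloxy)-4,6-dimethoxyphenyl]lithium | [Li]c1c(OC)cc(OC)cc1OC(=O)N(CC)CC | intermediate (not isolated)
4 | 2-iodo-3,5-dimethoxyphenyl N,N-diethylcarbamate | COc1cc(OC)c(I)c(OC(=O)N(CC)CC)c1 | intermediate
5 | 2-isopropoxy-4,4,5,5-tetramethyl-1,3,2-dioxaborolane | CC(C)OB1OC(C)(C)C(C)(C)O1 | starting material
6 | [2-(diethylcarbamoyloxy)-3-iodo-4,6-dimethoxyphenyl]lithium | [Li]c1c(OC)cc(OC)c(I)c1OC(=O)N(CC)CC | intermediate (not isolated)
7 | lithium [2-(diethylcarbamoyloxy)-3-iodo-4,6-dimethoxyphenyl](isopropoxy)(2,3-dimethylbutane-2,3-diolato)borate | [Li+].COc1cc(OC)c([B-]2(OC(C)C)OC(C)(C)C(C)(C)O2)c(OC(=O)N(CC)CC)c1I | intermediate (not isolated)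
8 | 2-iodo-3,5-dimethoxy-6-(4,4,5,5-tetramethyl-1,3,2-dioxaborolan-2-yl)phenyl N,N-diethylcarbamate | COc1cc(OC)c(B2OC(C)(C)C(C)(C)O2)c(OC(=O)N(CC)CC)c1I | intermediate
9 | chlorobis(cyclopentadienyl)zirconium 2-iodo-3,5-dimethoxy-6-(4,4,5,5-tetramethyl-1,3,2-dioxaborolan-2-yl)phenoxide | COc1cc(OC)c(B2OC(C)(C)C(C)(C)O2)c(O[Zr](Cl)(C3C=CC=C3)C4C=CC=C4)c1I | intermediate (not isolated)
10 | 2-iodo-3,5-dimethoxy-6-(4,4,5,5-tetramethyl-1,3,2-dioxaborolan-2-yl)phenol | COc1cc(OC)c(B2OC(C)(C)C(C)(C)O2)c(O)c1I | intermediate
11 | 2-iodo-3,5-dimethoxy-6-(4,4,5,5-tetramethyl-1,3,2-dioxaborolan-2-yl)phenyl trifluoromethanesulfonate | COc1cc(OC)c(B2OC(C)(C)C(C)(C)O2)c(OS(=O)(=O)C(F)(F)F)c1I | intermediate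
12 | ethyl 3-(3,4-dimethoxyphenyl)-3-oxopropanoate | CCOC(=O)CC(=O)c1ccc(OC)c(OC)c1 | starting material
13 | ethyl (3S)-3-(3,4-dimethoxyphenyl)-3-hydroxypropanoate | CCOC(=O)C[C@H](O)c1ccc(OC)c(OC)c1 | intermediate
14 | (3S)-3-(3,4-dimethoxyphenyl)-3-hydroxy-N-methoxy-N-methylpropanamide | COc1ccc([C@@H](O)CC(=O)N(C)OC)cc1OC | intermediate
15 | chloromagnesium (1S)-1-(3,4-dimethoxyphenyl)-3-[methoxy(methyl)amino]-3-oxopropan-1-olate | COc1ccc([C@@H](O[Mg]Cl)CC(=O)N(C)OC)cc1OC | intermediate (not isolated)
16 | chloro[4,6-dimethoxy-3-(4,4,5,5-tetramethyl-1,3,2-dioxaborolan-2-yl)-2-(trifluoromethanesulfonyloxy)phenyl]magnesium | COc1cc(OC)c(B2OC(C)(C)C(C)(C)O2)c(OS(=O)(=O)C(F)(F)F)c1[Mg]Cl | intermediate (not isolated)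
17 | 1,2-didehydro-3,5-dimethoxy-6-(4,4,5,5-tetramethyl-1,3,2-dioxaborolan-2-yl)benzene | COC1=CC(OC)=C(B2OC(C)(C)C(C)(C)O2)C#C1 | intermediate (not isolated)
18 | chloro{2-[(1S)-1-(3,4-dimethoxyphenyl)-3-[methoxy(methyl)amino]-3-oxopropoxy]-4,6-dimethoxy-3-(4,4,5,5-tetramethyl-1,3,2-dioxaborolan-2-yl)phenyl}magnesium | COc1ccc([C@@H](Oc2c([Mg]Cl)c(OC)cc(OC)c2B3OC(C)(C)C(C)(C)O3)CC(=O)N(C)OC)cc1OC | intermediate (not isolated)
19 | chloromagnesium (2S)-2-(3,4-dimethoxyphenyl)-5,7-dimethoxy-4-[methoxy(methyl)amino]-8-(4,4,5,5-tetramethyl-1,3,2-dioxaborolan-2-yl)chroman-4-olate | COc1ccc([C@@H]2CC(O[Mg]Cl)(N(C)OC)c3c(OC)cc(OC)c(B4OC(C)(C)C(C)(C)O4)c3O2)cc1OC | intermediate (not isolated)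
20 | (2S)-2-(3,4-dimethoxyphenyl)-5,7-dimethoxy-8-(4,4,5,5-tetramethyl-1,3,2-dioxaborolan-2-yl)chroman-4-one | COc1ccc([C@@H]2CC(=O)c3c(OC)cc(OC)c(B4OC(C)(C)C(C)(C)O4)c3O2)cc1OC | intermediate
21 | (2S)-2-(3,4-dimethoxyphenyl)-8-hydroxy-5,7-dimethoxychroman-4-one | COc1ccc([C@@H]2CC(=O)c3c(OC)cc(OC)c(O)c3O2)cc1OC | intermediate
22 | (2S)-2-(3,4-dimethoxyphenyl)-5,7,8-trimethoxychroman-4-one | COc1ccc([C@@H]2CC(=O)c3c(OC)cc(OC)c(OC)c3O2)cc1OC | target

## Step count and risks

Total step count: 10. Longest linear sequence: 8 steps (steps 1, 2, 3, 4, 5, 8, 9 and 10 from 1); the second branch (steps 6 and 7 from 12) joins at step 8.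

Least certain steps, the proposed new method first:

**Step 8.** The most likely failure is slow intermolecular capture of the short-lived aryne by a weakly nucleophilic, chelated magnesium alkoxide. The aryne would then be consumed by the exchange reagent or by aryl Grignard species, or the C4a anion would be protonated before it acylates. A second risk is elimination of triflate towards the boron side after alkoxide binds to boron.

The fallback uses known chemistry, sets out from 10 and 12, and returns at 20. 12 would be reduced as in step 6 but with RuCl(p-cymene)[(R,R)-TsDPEN], giving ethyl (3R)-3-(3,4-dimethoxyphenyl)-3-hydroxypropanoate F1. F1 would be converted as in step 7 into (3R)-3-(3,4-dimethoxyphenyl)-3-hydroxy-N-methoxy-N-methylpropanamide F2. A Mitsunobu etherification of 10 with F2 (PPh3, DIAD, toluene, 0 °C) would invert the carbinol and give (3S)-3-(3,4-dimethoxyphenyl)-3-[2-iodo-3,5-dimethoxy-6-(4,4,5,5-tetramethyl-1,3,2-dioxaborolan-2-yl)phenoxy]-N-methoxy-N-methylpropanamide F3. Iodine–magnesium exchange on F3 with i-PrMgCl·LiCl (THF, −20 to 0 °C), helped by the two ortho oxygen substituents, would give 18 directly. 18 closes to 19 and, after acetic acid, to 20 (a Parham-type cyclisation onto a Weinreb amide). The price is that the C2–O bond is then made by substitution at the ionisable benzylic carbon with a hindered phenol, so the enantiomeric purity of F3 would need checking.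

**Step 3.** The most likely failure is iodine transfer between the new aryllithium and unreacted iodide (halogen scrambling), or consumption of the amide base by the borate, giving incomplete or scrambled borylation. Loss of boron from the very electron-rich ring during work-up is a further risk.

The fallback sets out from 2 and returns at 8, changing the order of the two functionalisations. 2 would be lithiated as in step 2 (via 3) and trapped with 5, giving 3,5-dimethoxy-2-(4,4,5,5-tetramethyl-1,3,2-dioxaborolan-2-yl)phenyl N,N-diethylcarbamate F4. The remaining carbamate-flanked position of F4 would then be magnesiated with TMPMgCl·LiCl (THF, 0 °C to rt), a base that tolerates boronic esters, and quenched with I2 to give 8. No aryl iodide is then ever exposed to an organolithium.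

**Step 4.** The most likely failure is hydride delivery to boron, or slow collapse of the adduct of a carbamate hindered on both sides, together with protodeboronation of the free, very electron-rich phenol on work-up.

The fallback sets out from 1 and returns at 10, replacing the carbamate with an acetal director that is removed without reduction. 1 would be converted into 1,3-dimethoxy-5-(methoxymethoxy)benzene F5 (chloromethyl methyl ether generated and consumed in solution from dimethoxymethane, AcCl and catalytic ZnBr2, then 1 and i-Pr2NEt). F5 would be lithiated between the acetal and a methoxy group (n-BuLi, TMEDA, THF, −78 to 0 °C) and iodinated to 2-iodo-1,5-dimethoxy-3-(methoxymethoxy)benzene F6. F6 would be borylated as in step 3 to 2-[3-iodo-4,6-dimethoxy-2-(methoxymethoxy)phenyl]-4,4,5,5-tetramethyl-1,3,2-dioxaborolane F7. The acetal of F7 would be removed with TMSOTf and 2,2′-bipyridyl (CH2Cl2, 0 °C; then H2O) to give 10. The cost is a weaker directing group, so the first lithiation is less certain to avoid the position between the two methoxy groups.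

**Step 9.** The most likely failure is opening of ring C under the aqueous oxidant (retro-oxa-Michael, with loss of C2 configuration), or protodeboronation competing with oxidation.

The fallback sets out from 20 and returns at 22, bypassing 21 and step 10. It is a copper-mediated oxidative methoxylation of the boronate (Chan–Lam type: Cu(OAc)2, DMAP, MeOH, 4 Å molecular sieves, O2, 40 °C), which turns C–B directly into C–OMe under non-aqueous, weakly basic conditions. It makes no new compound (F0). Its weakness is that boronates substituted at both ortho positions transmetalate slowly.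

## Further compounds

F1 | step 8 | ethyl (3R)-3-(3,4-dimethoxyphenyl)-3-hydroxypropanoate | CCOC(=O)C[C@@H](O)c1ccc(OC)c(OC)c1
F2 | step 8 | (3R)-3-(3,4-dimethoxyphenyl)-3-hydroxy-N-methoxy-N-methylpropanamide | COc1ccc([C@H](O)CC(=O)N(C)OC)cc1OC
F3 | step 8 | (3S)-3-(3,4-dimethoxyphenyl)-3-[2-iodo-3,5-dimethoxy-6-(4,4,5,5-tetramethyl-1,3,2-dioxaborolan-2-yl)phenoxy]-N-methoxy-N-methylpropanamide | COc1ccc([C@@H](Oc2c(I)c(OC)cc(OC)c2B3OC(C)(C)C(C)(C)O3)CC(=O)N(C)OC)cc1OC
F4 | step 3 | 3,5-dimethoxy-2-(4,4,5,5-tetramethyl-1,3,2-dioxaborolan-2-yl)phenyl N,N-diethylcarbamate | COc1cc(OC)c(B2OC(C)(C)C(C)(C)O2)c(OC(=O)N(CC)CC)c1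
F5 | step 4 | 1,3-dimethoxy-5-(methoxymethoxy)benzene | COCOc1cc(OC)cc(OC)c1
F6 | step 4 | 2-iodo-1,5-dimethoxy-3-(methoxymethoxy)benzene | COCOc1cc(OC)cc(OC)c1I
F7 | step 4 | 2-[3-iodo-4,6-dimethoxy-2-(methoxymethoxy)phenyl]-4,4,5,5-tetramethyl-1,3,2-dioxaborolane | COCOc1c(B2OC(C)(C)C(C)(C)O2)c(OC)cc(OC)c1I
F0 | step 9 | none | none
A1 | alternative 1 | (2S,4S)-4-(tert-butyldimethylsilyloxy)-2-(3,4-dimethoxyphenyl)-7-methoxychromane-5,8-diol | COc1ccc([C@@H]2C[C@H](O[Si](C)(C)C(C)(C)C)c3c(O)cc(OC)c(O)c3O2)cc1OC
A2 | alternative 1 | 4-[(2S,4S)-4-(tert-butyldimethylsilyloxy)-2-(3,4-dimethoxyphenyl)-3,4-dihydro-2H-pyran-6-yl]-4-hydroxy-3-methoxycyclobut-2-en-1-one | COc1ccc([C@@H]2C[C@H](O[Si](C)(C)C(C)(C)C)C=C(C3(O)C(OC)=CC3=O)O2)cc1OC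
A3 | alternative 1 | tert-butyl{[(2S,4S)-2-(3,4-dimethoxyphenyl)-3,4-dihydro-2H-pyran-4-yl]oxy}dimethylsilane | COc1ccc([C@@H]2C[C@H](O[Si](C)(C)C(C)(C)C)C=CO2)cc1OC
A4 | alternative 1 | 3-methoxycyclobut-3-ene-1,2-dione | COC1=CC(=O)C1=O
A5 | alternative 2 | (2S)-4-(tert-butyldimethylsilyloxy)-2-(3,4-dimethoxyphenyl)-5,7,8-trimethoxy-2H-chromene | COc1ccc([C@@H]2C=C(O[Si](C)(C)C(C)(C)C)c3c(OC)cc(OC)c(OC)c3O2)cc1OC
A6 | alternative 2 | tert-butyl{[1-(2-{[(1S)-1-(3,4-dimethoxyphenyl)prop-2-en-1-yl]oxy}-3,4,6-trimethoxyphenyl)ethenyl]oxy}dimethylsilane | COc1ccc([C@@H](Oc2c(OC)c(OC)cc(OC)c2C(=C)O[Si](C)(C)C(C)(C)C)C=C)cc1OC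
A7 | alternative 2 | 1-(2-hydroxy-3,4,6-trimethoxyphenyl)ethan-1-one | CC(=O)c1c(O)c(OC)c(OC)cc1OC
A8 | alternative 3 | (2S,4S)-2-(3,4-dimethoxyphenyl)-4,5,7,8-tetramethoxychromane | COc1ccc([C@@H]2C[C@H](OC)c3c(OC)cc(OC)c(OC)c3O2)cc1OC
A9 | alternative 3 | 2-hydroxy-3,4,6-trimethoxybenzaldehyde | O=Cc1c(O)c(OC)c(OC)cc1OC
A10 | alternative 3 | 3,4-dimethoxystyrene | C=Cc1ccc(OC)c(OC)c1
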